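**Strategy.** The target is cut at C2–C3 of ring B (spiro[5.5]undecane numbering: C2 = CHBr, C3 = C(OH)CH3, C6 = spiro carbon). The trans bromohydrin is read as the retron of a C2=C3 alkene, so ring B is closed by ring-closing metathesis of an allyl and a 3-methylbut-3-enyl arm held on the quaternary C6 of a ring A ketone (gem-dialkyl effect). The precursor is a 2,2-disubstituted 4-bromo-3,3-dimethylcyclohexanone whose C6 centre is set by conjugate addition and axial Mukaiyama–Michael trapping. The C7 ketone then steers Br and OH onto C2 and C3 before it becomes the C7 methyl alkene.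

Key step: step 7

Remark: atom numbers are those of the target (ring B = C1–C5, spiro C6, ring A = C7–C11) and are kept for all intermediates; the C10–Br bond is assumed to sit equatorial in the ring A half-chairs.

**Step 1**
Reactants: 1 tert-butyl acetoacetate; 2 prenyl bromide (1-bromo-3-methylbut-2-ene)
Product: 4 tert-butyl 7-methyl-3-oxooct-6-enoate, via sodium lithium dianion of tert-butyl acetoacetate 3 (not isolated)
Conditions: NaH, THF, 0 °C; n-BuLi, 0 °C; then 2; aq. NH4Cl
Reagents that add atoms: none
Why: Acetoacetate dianion gamma-alkylation, in which the more reactive terminal carbanion displaces the allylic bromide; no stereocenter is formed.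

**Step 2**
Reactants: 4 tert-butyl 7-methyl-3-oxooct-6-enoate
Product: 5 tert-butyl (1S,3S)-3-bromo-2,2-dimethyl-6-oxocyclohexane-1-carboxylate
Conditions: DBDMH (0.55 equiv), (R)-BINOL-derived thiophosphoramide (10 mol %, enantiomer chosen to deliver the 3S bromide), toluene–CH2Cl2, −78 °C
Reagents that add atoms: 1,3-dibromo-5,5-dimethylhydantoin (DBDMH), CC1(C)N(Br)C(=O)N(Br)C1=O
Why: Proposed new method: a bromenium ion bound to the chiral Lewis base should be transferred to one face of the trisubstituted alkene, and the enol carbon of the keto ester should open the bromonium ion at the tertiary carbon through a chair transition state with equatorial C–Br, which sets C10 as S while the enolizable ester carbon settles equatorial; the closest known reaction types are the Lewis base-catalysed enantioselective bromocyclization of homogeranylarenes and the racemic bromonium-induced cyclization of polyenes that end in a beta-keto ester.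

**Step 3**
Reactants: 5 tert-butyl (1S,3S)-3-bromo-2,2-dimethyl-6-oxocyclohexane-1-carboxylate
Product: 7 (4S)-4-bromo-3,3-dimethyl-2-methylidenecyclohexan-1-one, via beta-keto acid 6 (not isolated)
Conditions: TFA, CH2Cl2, 0 °C; then 37% aq. HCHO, Et2NH, AcOH, THF, 0 °C to rt
Reagents that add atoms: formaldehyde, C=O
Why: Acidolysis gives the beta-keto acid, whose Mannich adduct should fragment with loss of CO2 and amine (decarboxylative Mannich methylenation) and so place the methylidene group regiospecifically on the hindered alpha-carbon; the bromide stereocenter is untouched.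

**Step 4**
Reactants: 7 (4S)-4-bromo-3,3-dimethyl-2-methylidenecyclohexan-1-one
Product: 8 {[(4S)-4-bromo-3,3-dimethyl-2-(prop-2-en-1-yl)cyclohex-1-en-1-yl]oxy}trimethylsilane
Conditions: CH2=CHMgBr, CuBr·SMe2 (10 mol %), TMSCl, THF, −78 °C; Et3N, cold aq. NaHCO3
Reagents that add atoms: vinylmagnesium bromide, C=C[Mg]Br; chlorotrimethylsilane, C[Si](C)(C)Cl
Why: Copper-catalysed 1,4-addition of the vinyl Grignard reagent with TMSCl trapping should turn the methylidene group into the allyl arm and deliver the tetrasubstituted silyl enol ether regiospecifically; no stereocenter is formed.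

**Step 5**
Reactants: 8 silyl enol ether; 9 methyl vinyl ketone (but-3-en-2-one)
Product: 10 (2S,4S)-4-bromo-3,3-dimethyl-2-(3-oxobutyl)-2-(prop-2-en-1-yl)cyclohexan-1-one
Conditions: TiCl4, CH2Cl2, −78 °C; aq. NaHCO3
Reagents that add atoms: none
Why: Mukaiyama–Michael addition creates the quaternary C6, and the enone should approach along the axial trajectory on the face anti to the pseudoaxial C11 methyl of the half-chair with equatorial C10–Br, so that the 3-oxobutyl arm enters trans to bromine and the allyl arm ends cis to it (substrate control).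

**Step 6**
Reactants: 10 (2S,4S)-4-bromo-3,3-dimethyl-2-(3-oxobutyl)-2-(prop-2-en-1-yl)cyclohexan-1-one
Product: 11 (2S,4S)-4-bromo-3,3-dimethyl-2-(3-methylbut-3-en-1-yl)-2-(prop-2-en-1-yl)cyclohexan-1-one
Conditions: Ph3PCH3Br, KOtBu, THF, 0 °C
Reagents that add atoms: methyltriphenylphosphonium bromide (as its ylide), C[P+](c1ccccc1)(c1ccccc1)c1ccccc1.[Br-]
Why: Wittig methylenation should occur only at the unhindered methyl ketone, because the ring ketone is flanked by the quaternary carbon and a syn-axial methyl group; no stereocenter is affected.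

**Step 7**
Reactants: 11 (2S,4S)-4-bromo-3,3-dimethyl-2-(3-methylbut-3-en-1-yl)-2-(prop-2-en-1-yl)cyclohexan-1-one
Product: 12 (4S,6S)-4-bromo-5,5,9-trimethylspiro[5.5]undec-8-en-1-one
Conditions: RuCl2(=CHPh)(PCy3)(H2IMes) (second-generation Grubbs catalyst, 5 mol %), CH2Cl2 (0.01 M), 40 °C
Reagents that add atoms: none
Why: The ruthenium alkylidene should initiate at the monosubstituted allyl alkene, add to the 1,1-disubstituted alkene of the other arm in a [2+2] cycloaddition and release the ring B alkene by cycloreversion, with loss of ethene as the driving force. The closest known reaction type is ring-closing metathesis of a 1,7-diene with one gem-disubstituted alkene to a 1-methylcyclohexene. The six-membered ring B is closed by formation of the C2=C3 bond, a closure that the two arms on the quaternary C6 favour through the gem-dialkyl effect. No stereocenter is formed, and the configurations at C6 and C10 are not touched. The step needs chemoselectivity for the two terminal alkenes over the ketone and the secondary bromide and cyclization over oligomerization, which the neutral catalyst, the 1,7-relationship of the alkenes and dilution should secure.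

**Step 8**
Reactants: 12 (4S,6S)-4-bromo-5,5,9-trimethylspiro[5.5]undec-8-en-1-one
Product: 14 (4S,6S,8R,9R)-4,8-dibromo-9-hydroxy-5,5,9-trimethylspiro[5.5]undecan-1-one, via bridged oxocarbenium ion 13 (not isolated)
Conditions: NBS (1.05 equiv), (CF3)2CHOH–CH2Cl2 (1:4), −20 °C; then H2O, NaHCO3
Reagents that add atoms: N-bromosuccinimide, O=C1CCC(=O)N1Br; water, O
Why: The bromonium ion should form on the ring B face anti to the axial C7 carbonyl carbon, and the carbonyl oxygen, held 1,4 across ring B, should open it at the tertiary C3 through a boat to a 2-oxabicyclo[2.2.2]octane oxocarbenium ion that water converts into the hydroxy ketone (halohydrin formation with neighbouring carbonyl participation), which places C3–OH syn to C7 and C2–Br anti to it, the diequatorial trans bromohydrin that direct diaxial opening would not give.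

**Step 9**
Reactants: 14 (4S,6S,8R,9R)-4,8-dibromo-9-hydroxy-5,5,9-trimethylspiro[5.5]undecan-1-one
Product: 16 (4S,6S,8R,9R)-4,8-dibromo-9-hydroxy-5,5,9-trimethylspiro[5.5]undec-1-en-1-yl trifluoromethanesulfonate, via dipotassium alkoxide enolate 15 (not isolated)
Conditions: KN(SiMe3)2 (2.2 equiv), THF, −78 °C; then PhNTf2; aq. NH4Cl
Reagents that add atoms: N-phenylbis(trifluoromethanesulfonimide), O=S(=O)(N(c1ccccc1)S(=O)(=O)C(F)(F)F)C(F)(F)F
Why: Enol triflate formation: deprotonation can occur only at C8 because C6 is quaternary, the enolate is O-sulfonylated, and the hindered tertiary alkoxide and the diequatorial bromohydrin, which cannot reach the anti-periplanar geometry for epoxide closure, should survive at low temperature; no stereocenter changes.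

**Step 10**
Reactants: 16 enol triflate
Product: 17 (2R,3R,6R,10S)-2,10-dibromo-3,7,11,11-tetramethylspiro[5.5]undec-7-en-3-ol (target)
Conditions: MeZnCl (3 equiv), Pd(PPh3)4 (5 mol %), THF, 40 °C
Reagents that add atoms: methylzinc chloride, C[Zn]Cl
Why: Negishi coupling (oxidative addition of zerovalent palladium to the vinyl triflate, transmetalation from zinc, reductive elimination) installs the C7 methyl group with the alkene fixed at C7=C8, while the unactivated secondary bromides should not react with Pd(PPh3)4 under these conditions; no stereocenter changes.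

**Compound list**
1 | tert-butyl acetoacetate | CC(=O)CC(=O)OC(C)(C)C | starting material
2 | prenyl bromide | CC(C)=CCBr | starting material
3 | sodium lithium dianion of tert-butyl acetoacetate | [CH2-]C(=O)[CH-]C(=O)OC(C)(C)C.[Na+].[Li+] | intermediate (not isolated)
4 | tert-butyl 7-methyl-3-oxooct-6-enoate | CC(C)=CCCC(=O)CC(=O)OC(C)(C)C | intermediate
5 | tert-butyl (1S,3S)-3-bromo-2,2-dimethyl-6-oxocyclohexane-1-carboxylate | O=C1CC[C@H](Br)C(C)(C)[C@@H]1C(=O)OC(C)(C)C | intermediate
6 | (1S,3S)-3-bromo-2,2-dimethyl-6-oxocyclohexane-1-carboxylic acid | O=C1CC[C@H](Br)C(C)(C)[C@@H]1C(=O)O | intermediate (not isolated)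
7 | (4S)-4-bromo-3,3-dimethyl-2-methylidenecyclohexan-1-one | C=C1C(=O)CC[C@H](Br)C1(C)C | intermediate
8 | {[(4S)-4-bromo-3,3-dimethyl-2-(prop-2-en-1-yl)cyclohex-1-en-1-yl]oxy}trimethylsilane | C=CCC1=C(O[Si](C)(C)C)CC[C@H](Br)C1(C)C | intermediate
9 | methyl vinyl ketone | CC(=O)C=C | starting material
10 | (2S,4S)-4-bromo-3,3-dimethyl-2-(3-oxobutyl)-2-(prop-2-en-1-yl)cyclohexan-1-one | CC(=O)CC[C@@]1(CC=C)C(=O)CC[C@H](Br)C1(C)C | intermediate
11 | (2S,4S)-4-bromo-3,3-dimethyl-2-(3-methylbut-3-en-1-yl)-2-(prop-2-en-1-yl)cyclohexan-1-one | CC(=C)CC[C@@]1(CC=C)C(=O)CC[C@H](Br)C1(C)C | intermediate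
12 | (4S,6S)-4-bromo-5,5,9-trimethylspiro[5.5]undec-8-en-1-one | CC1=CC[C@]2(CC1)C(=O)CC[C@H](Br)C2(C)C | intermediate
13 | oxocarbenium ion with the C7 carbonyl oxygen bonded to C3 (2-oxabicyclo[2.2.2]octane core, C2–Br anti to oxygen), succinimide salt | C1(=[O+]3)CC[C@H](Br)C(C)(C)[C@@]12CC[C@]3(C)[C@H](Br)C2.O=C1CCC(=O)[N-]1 | intermediate (not isolated)
14 | (4S,6S,8R,9R)-4,8-dibromo-9-hydroxy-5,5,9-trimethylspiro[5.5]undecan-1-one | O=C1CC[C@H](Br)C(C)(C)[C@@]12CC[C@@](C)(O)[C@H](Br)C2 | intermediate
15 | dipotassium salt of 14 (C3 alkoxide, C7 enolate) | [O-]C1=CC[C@H](Br)C(C)(C)[C@@]12CC[C@@](C)([O-])[C@H](Br)C2.[K+].[K+] | intermediate (not isolated)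
16 | (4S,6S,8R,9R)-4,8-dibromo-9-hydroxy-5,5,9-trimethylspiro[5.5]undec-1-en-1-yl trifluoromethanesulfonate | O=S(=O)(OC1=CC[C@H](Br)C(C)(C)[C@@]12CC[C@@](C)(O)[C@H](Br)C2)C(F)(F)F | intermediate
17 | (2R,3R,6R,10S)-2,10-dibromo-3,7,11,11-tetramethylspiro[5.5]undec-7-en-3-ol | CC1=CC[C@H](Br)C(C)(C)[C@@]12CC[C@@](C)(O)[C@H](Br)C2 | target

**Total step count:** 10. **Longest linear sequence:** 10 steps.

**Steps most likely to fail**

Step 2. The bromenium transfer may show poor enantiofacial discrimination, and the keto ester may be brominated at its alpha-carbon or close through oxygen instead of carbon. The fallback uses known chemistry and sets out from 4. Cyclization without a chiral catalyst by 2,4,4,6-tetrabromocyclohexa-2,5-dienone in MeNO2 should give racemic tert-butyl cis-3-bromo-2,2-dimethyl-6-oxocyclohexane-1-carboxylate F1. Its enantiomers are separated by preparative chromatography on a chiral stationary phase, and the (1S,3S) enantiomer is 5, where the route is rejoined.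

Step 8. External water may open the bromonium ion in the diaxial sense faster than the carbonyl oxygen does, which would invert both C2 and C3, and excess reagent may brominate C8. The fallback uses a different ring closure and sets out from 10.
- Ozonolysis of the allyl group (O3, CH2Cl2, −78 °C; PPh3) should give 2-[(1S,3S)-3-bromo-2,2-dimethyl-6-oxo-1-(3-oxobutyl)cyclohexyl]acetaldehyde F2.
- An intramolecular crossed benzoin reaction catalysed by an aminoindanol-derived N-pentafluorophenyl triazolium salt and Et3N joins C2 to C3, with catalyst control at C3, to give (4S,6S,9R)-4-bromo-9-hydroxy-5,5,9-trimethylspiro[5.5]undecane-1,8-dione F3.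
- LiBH(s-Bu)3 at −78 °C should reduce only the C2 ketone from the equatorial side to the cis diol (4S,6S,8S,9R)-4-bromo-8,9-dihydroxy-5,5,9-trimethylspiro[5.5]undecan-1-one F4.
- 1,1'-Sulfonyldiimidazole and NaH convert it into the C2,C3 cyclic sulfate F5.
- LiBr in THF opens the sulfate at C2 with inversion to the lithium C3 sulfate monoester of the bromohydrin F6, and dilute H2SO4 in wet THF hydrolyses it to 14, where the route is rejoined.

Step 5. Bond formation at the congested silyl enol ether carbon may be slower than protodesilylation, and facial selectivity at C6 may be low. The fallback sets out from 7. The same copper-catalysed vinyl addition without TMSCl gives the bromomagnesium enolate F7. It is trapped in the flask by 3-(trimethylsilyl)but-3-en-2-one in an anionic Michael addition to (2R,4S)-4-bromo-3,3-dimethyl-2-(prop-2-en-1-yl)-2-[3-oxo-2-(trimethylsilyl)butyl]cyclohexan-1-one F8, a mixture at the silyl-bearing carbon. KF in MeOH removes the silyl group and gives 10, where the route is rejoined.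

**Further compounds**
F1 | step 2 | racemic tert-butyl cis-3-bromo-2,2-dimethyl-6-oxocyclohexane-1-carboxylate | O=C1CCC(Br)C(C)(C)C1C(=O)OC(C)(C)C
F2 | step 8 | 2-[(1S,3S)-3-bromo-2,2-dimethyl-6-oxo-1-(3-oxobutyl)cyclohexyl]acetaldehyde | CC(=O)CC[C@@]1(CC=O)C(=O)CC[C@H](Br)C1(C)C
F3 | step 8 | (4S,6S,9R)-4-bromo-9-hydroxy-5,5,9-trimethylspiro[5.5]undecane-1,8-dione | O=C1CC[C@H](Br)C(C)(C)[C@@]12CC[C@@](C)(O)C(=O)C2
F4 | step 8 | (4S,6S,8S,9R)-4-bromo-8,9-dihydroxy-5,5,9-trimethylspiro[5.5]undecan-1-one | O=C1CC[C@H](Br)C(C)(C)[C@@]12CC[C@@](C)(O)[C@@H](O)C2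
F5 | step 8 | C2,C3 cyclic sulfate of F4 | O=C1CC[C@H](Br)C(C)(C)[C@@]12CC[C@@]3(C)OS(=O)(=O)O[C@H]3C2
F6 | step 8 | lithium C3 sulfate monoester of 14 | O=C1CC[C@H](Br)C(C)(C)[C@@]12CC[C@@](C)(OS(=O)(=O)[O-])[C@H](Br)C2.[Li+]
F7 | step 5 | bromomagnesium (4S)-4-bromo-3,3-dimethyl-2-(prop-2-en-1-yl)cyclohex-1-en-1-olate | C=CCC1=C(O[Mg]Br)CC[C@H](Br)C1(C)C
F8 | step 5 | (2R,4S)-4-bromo-3,3-dimethyl-2-(prop-2-en-1-yl)-2-[3-oxo-2-(trimethylsilyl)butyl]cyclohexan-1-one | CC(=O)C([Si](C)(C)C)C[C@@]1(CC=C)C(=O)CC[C@H](Br)C1(C)C
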